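**Retrosynthetic overview**
- The target comes from selective acetylation of the C8 secondary alcohol of a cis-7,8-diol, which comes from a two-fold hydride reduction (C1, then the C8 ketone) of a chloro-azaphilone.
- The azaphilone comes from an o-alkynylbenzaldehyde: cycloisomerization closes the pyran ring, then a catalytic enantioselective hydroxylation at C7 (the new step) dearomatizes the carbocycle.
- The o-alkynylbenzaldehyde comes from Sonogashira coupling of a fully substituted bromo-chloro-resorcinol aldehyde (three steps from 5-bromoresorcinol) with a chiral dienyne.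
- The dienyne comes from Wittig and Horner–Wadsworth–Emmons extension of (R)-2-methylbutanol, whose stereocentre is set by asymmetric hydrogenation of tiglic acid.
- Ring order: the benzene ring is bought; the pyran ring is the only ring formed (step 9), and the benzene ring is dearomatized in the same flask.

Assumption: the facial sense of the new hydroxylation cannot be predicted, so the catalyst pseudo-enantiomer (cinchoninium or cinchonidinium, both commercial) that gives the 7R alcohol in a test run is the one used.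

Step 1
Reactants: 1 tiglic acid [(2E)-2-methylbut-2-enoic acid]
Product: 2 (2R)-2-methylbutanoic acid
Conditions: H2 (1.5 atm), Ru(OAc)2[(R)-H8-BINAP] (0.5 mol%), MeOH, 15 °C
Reagents that add atoms: none
Why: Noyori-type asymmetric hydrogenation of an α,β-unsaturated acid, in which the carboxylate-bound chiral ruthenium diphosphine complex delivers H2 to one face of the alkene and sets the R centre that becomes C5 of the side chain.

Step 2
Reactants: 2 (2R)-2-methylbutanoic acid
Product: 3 (2R)-2-methylbutan-1-ol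
Conditions: LiAlH4, THF, 0 °C → rt
Reagents that add atoms: none
Why: hydride reduction of the carboxylic acid to the primary alcohol, which does not touch the stereocentre.

Step 3
Reactants: 3 (2R)-2-methylbutan-1-ol; 4 2-(triphenyl-λ5-phosphanylidene)propanal
Product: 6 (2E,4R)-2,4-dimethylhex-2-enal, via (2R)-2-methylbutanal 5 (not isolated)
Conditions: PhI(OAc)2, TEMPO (10 mol%), CH2Cl2, rt; then 4 (1.05 equiv), 40 °C
Reagents that add atoms: none
Why: TEMPO/PhI(OAc)2 oxidation followed by in-situ Wittig olefination with a stabilized formyl ylide gives the E-trisubstituted enal under non-basic conditions, so the epimerizable aldehyde 5 is trapped without loss of the R centre.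

Step 4
Reactants: 6 (2E,4R)-2,4-dimethylhex-2-enal; 7 diethyl [3-(trimethylsilyl)prop-2-yn-1-yl]phosphonate
Product: 9 (3E,5E,7R)-5,7-dimethylnona-3,5-dien-1-yne, via TMS-dienyne 8 (not isolated)
Conditions: 7, LiN(SiMe3)2, THF, −78 °C (pre-formed anion), then 6, −78 → 0 °C; then K2CO3, MeOH, rt
Reagents that add atoms: none
Why: Horner–Wadsworth–Emmons olefination with the propargylic phosphonate anion gives the E-enyne by 1,2-addition at −78 °C (no γ-deprotonation of the enal), and K2CO3/MeOH then removes the alkynyl silyl group.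

Step 5
Reactants: 10 5-bromobenzene-1,3-diol (5-bromoresorcinol)
Product: 11 2-bromo-4,6-dihydroxybenzaldehyde
Conditions: POCl3, DMF, MeCN, 0 °C → rt; then H2O, 50 °C
Reagents that add atoms: N,N-dimethylformamide, CN(C)C=O; water, O
Why: Vilsmeier–Haack formylation at the resorcinol 4-position (para to one OH, ortho to the other), as in the orcinol-to-orcylaldehyde case.

Step 6
Reactants: 11 2-bromo-4,6-dihydroxybenzaldehyde
Product: 12 6-bromo-2,4-dihydroxy-3-methylbenzaldehyde
Conditions: MeI, KOH, MeOH, rt → 60 °C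
Reagents that add atoms: iodomethane, CI
Why: C-methylation of the resorcinol dianion at the carbon between the two phenoxide oxygens, its most nucleophilic position; the yield is moderate because O-methylation competes.

Step 7
Reactants: 12 6-bromo-2,4-dihydroxy-3-methylbenzaldehyde
Product: 13 6-bromo-5-chloro-2,4-dihydroxy-3-methylbenzaldehyde
Conditions: NCS, MeCN, 0 °C → rt
Reagents that add atoms: N-chlorosuccinimide, O=C1CCC(=O)N1Cl
Why: electrophilic aromatic chlorination at the only free ring position, which is ortho and para to the two hydroxyl groups.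

Step 8
Reactants: 13 6-bromo-5-chloro-2,4-dihydroxy-3-methylbenzaldehyde; 9 (3E,5E,7R)-5,7-dimethylnona-3,5-dien-1-yne
Product: 14 5-chloro-6-[(3E,5E,7R)-5,7-dimethylnona-3,5-dien-1-yn-1-yl]-2,4-dihydroxy-3-methylbenzaldehyde
Conditions: PdCl2(PPh3)2 (5 mol%), CuI (10 mol%), Et3N, DMF, 60 °C
Reagents that add atoms: none
Why: Sonogashira coupling at the C–Br bond activated by the ortho formyl group, leaving the C–Cl bond, the free phenols and the aldehyde untouched.

Step 9
Reactants: 14 5-chloro-6-[(3E,5E,7R)-5,7-dimethylnona-3,5-dien-1-yn-1-yl]-2,4-dihydroxy-3-methylbenzaldehyde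
Product: 17 (7R)-5-chloro-3-[(1E,3E,5R)-3,5-dimethylhepta-1,3-dien-1-yl]-7-hydroxy-7-methyl-6H-isochromene-6,8(7H)-dione, via 2-benzopyrylium trifluoroacetate 15 (not isolated), via quinoidal anhydrobase 16 (not isolated)
Conditions: Au(OAc)3 (5 mol%), TFA (2 equiv), ClCH2CH2Cl, rt, 10 min; then toluene, powdered K2HPO4 (4 equiv), N-(9-anthracenylmethyl)cinchoninium or -cinchonidinium chloride (10 mol%, the pseudo-enantiomer that delivers 17), (±)-trans-3-phenyl-2-(phenylsulfonyl)oxaziridine (1.5 equiv), −30 °C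
Reagents that add atoms: trans-3-phenyl-2-(phenylsulfonyl)oxaziridine, O=S(=O)(c1ccccc1)N1OC1c1ccccc1
Why: Proposed new method: the known gold-catalysed 6-endo cycloisomerization of the o-alkynylbenzaldehyde closes the pyran ring to benzopyrylium 15, K2HPO4 frees its anhydrobase 16, a vinylogous 2-methyl-1,3-diketone enol whose enolate is nucleophilic only at C7 (C5 is blocked by Cl), and as a tight ion pair with the chiral quaternary ammonium cation (its 9-OH hydrogen-bonded to the oxaziridine) this enolate takes electrophilic oxygen on one face to set the 7R tertiary alcohol, the neutral non-acidic azaphilone releasing the catalyst; the closest known reaction types are phase-transfer-catalysed enantioselective α-hydroxylation of β-keto esters with N-sulfonyl oxaziridines and the copper–diamine or IBX oxidations that make azaphilones from the same precursors.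

Step 10
Reactants: 17 (7R)-5-chloro-3-[(1E,3E,5R)-3,5-dimethylhepta-1,3-dien-1-yl]-7-hydroxy-7-methyl-6H-isochromene-6,8(7H)-dione
Product: 19 (7R,8R,8aR)-5-chloro-3-[(1E,3E,5R)-3,5-dimethylhepta-1,3-dien-1-yl]-7,8-dihydroxy-7-methyl-1,7,8,8a-tetrahydro-6H-isochromen-6-one, via 8-ketone 18 (not isolated)
Conditions: NaBH4 (3 equiv), MeOH/CH2Cl2 (1:1), −78 → −20 °C; aqueous NH4Cl
Reagents that add atoms: none
Why: conjugate hydride addition to the oxocarbenium-like C1 gives the C8 enolate, methanol protonates it at C8a to ketone 18 whose C8a epimers equilibrate through that enolate, and the second hydride adds to C8 by polar Felkin–Anh axial attack anti to the C7–O bond on the epimer with C1 equatorial, which sets 8R (cis to the 7-OH) and 8aR (H8/H8a trans-diaxial) by dynamic kinetic resolution, while the C6 vinylogous-ester carbonyl is inert to NaBH4.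

Step 11
Reactants: 19 (7R,8R,8aR)-5-chloro-3-[(1E,3E,5R)-3,5-dimethylhepta-1,3-dien-1-yl]-7,8-dihydroxy-7-methyl-1,7,8,8a-tetrahydro-6H-isochromen-6-one
Product: 20 (7R,8R,8aR)-5-chloro-3-[(1E,3E,5R)-3,5-dimethylhepta-1,3-dien-1-yl]-7-hydroxy-7-methyl-6-oxo-1,7,8,8a-tetrahydro-6H-isochromen-8-yl acetate
Conditions: Ac2O (1.2 equiv), pyridine, DMAP (5 mol%), CH2Cl2, 0 °C
Reagents that add atoms: acetic anhydride, CC(=O)OC(C)=O
Why: DMAP-catalysed acylation acetylates the secondary C8 alcohol in preference to the hindered tertiary C7 alcohol, and the mild base does not epimerize C8a or eliminate the new acetate.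

**Compound list**
1 | tiglic acid, (2E)-2-methylbut-2-enoic acid | C/C=C(\C)C(=O)O | starting material
2 | (2R)-2-methylbutanoic acid | CC[C@@H](C)C(=O)O | intermediate
3 | (2R)-2-methylbutan-1-ol | CC[C@@H](C)CO | intermediate
4 | 2-(triphenyl-λ5-phosphanylidene)propanal | CC(C=O)=P(c1ccccc1)(c1ccccc1)c1ccccc1 | starting material
5 | (2R)-2-methylbutanal | CC[C@@H](C)C=O | intermediate
6 | (2E,4R)-2,4-dimethylhex-2-enal | CC[C@@H](C)/C=C(C)/C=O | intermediate
7 | diethyl [3-(trimethylsilyl)prop-2-yn-1-yl]phosphonate | CCOP(=O)(CC#C[Si](C)(C)C)OCC | starting material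
8 | trimethyl[(3E,5E,7R)-5,7-dimethylnona-3,5-dien-1-yn-1-yl]silane | CC[C@@H](C)/C=C(C)/C=C/C#C[Si](C)(C)C | intermediate
9 | (3E,5E,7R)-5,7-dimethylnona-3,5-dien-1-yne | CC[C@@H](C)/C=C(C)/C=C/C#C | intermediate
10 | 5-bromobenzene-1,3-diol | Oc1cc(O)cc(Br)c1 | starting material
11 | 2-bromo-4,6-dihydroxybenzaldehyde | O=Cc1c(O)cc(O)cc1Br | intermediate
12 | 6-bromo-2,4-dihydroxy-3-methylbenzaldehyde | O=Cc1c(O)c(C)c(O)cc1Br | intermediate
13 | 6-bromo-5-chloro-2,4-dihydroxy-3-methylbenzaldehyde | O=Cc1c(O)c(C)c(O)c(Cl)c1Br | intermediate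
14 | 5-chloro-6-[(3E,5E,7R)-5,7-dimethylnona-3,5-dien-1-yn-1-yl]-2,4-dihydroxy-3-methylbenzaldehyde | CC[C@@H](C)/C=C(C)/C=C/C#Cc1c(Cl)c(O)c(C)c(O)c1C=O | intermediate
15 | 5-chloro-3-[(1E,3E,5R)-3,5-dimethylhepta-1,3-dien-1-yl]-6,8-dihydroxy-7-methylisochromenylium trifluoroacetate | CC[C@@H](C)/C=C(C)/C=C/c1cc2c(Cl)c(O)c(C)c(O)c2c[o+]1.[O-]C(=O)C(F)(F)F | intermediate
16 | 5-chloro-3-[(1E,3E,5R)-3,5-dimethylhepta-1,3-dien-1-yl]-8-hydroxy-7-methyl-6H-isochromen-6-one | CC[C@@H](C)/C=C(C)/C=C/C1=CC2=C(Cl)C(=O)C(C)=C(O)C2=CO1 | intermediate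
17 | (7R)-5-chloro-3-[(1E,3E,5R)-3,5-dimethylhepta-1,3-dien-1-yl]-7-hydroxy-7-methyl-6H-isochromene-6,8(7H)-dione | CC[C@@H](C)/C=C(C)/C=C/C1=CC2=C(Cl)C(=O)[C@](C)(O)C(=O)C2=CO1 | intermediate
18 | (7R,8aR)-5-chloro-3-[(1E,3E,5R)-3,5-dimethylhepta-1,3-dien-1-yl]-7-hydroxy-7-methyl-1,8a-dihydro-6H-isochromene-6,8(7H)-dione | CC[C@@H](C)/C=C(C)/C=C/C1=CC2=C(Cl)C(=O)[C@](C)(O)C(=O)[C@H]2CO1 | intermediate
19 | (7R,8R,8aR)-5-chloro-3-[(1E,3E,5R)-3,5-dimethylhepta-1,3-dien-1-yl]-7,8-dihydroxy-7-methyl-1,7,8,8a-tetrahydro-6H-isochromen-6-one | CC[C@@H](C)/C=C(C)/C=C/C1=CC2=C(Cl)C(=O)[C@](C)(O)[C@H](O)[C@H]2CO1 | intermediate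
20 | (7R,8R,8aR)-5-chloro-3-[(1E,3E,5R)-3,5-dimethylhepta-1,3-dien-1-yl]-7-hydroxy-7-methyl-6-oxo-1,7,8,8a-tetrahydro-6H-isochromen-8-yl acetate | CC[C@@H](C)/C=C(C)/C=C/C1=CC2=C(Cl)C(=O)[C@](C)(O)[C@H](OC(C)=O)[C@H]2CO1 | target

**Totals**
Total step count: 11. Longest linear sequence: 8 steps (steps 1–4, then 8–11); the arene branch is 7 steps (5–11).

**Three steps most likely to fail**

Step 9 (the new hydroxylation). The enantioselectivity and sense of induction are untested, and the anhydrobase may dimerize or add nucleophiles at C1. The fallback sets out from 14 and uses the known copper-mediated enantioselective oxidative dearomatization of o-alkynylbenzaldehydes. Treating 14 with [Cu(MeCN)4]PF6, the (+)-sparteine surrogate and O2 in CH2Cl2 at −78 °C gives the vinylogous acid (3R)-5-chloro-6-[(3E,5E,7R)-5,7-dimethylnona-3,5-dien-1-yn-1-yl]-2,3-dihydroxy-3-methyl-4-oxocyclohexa-1,5-diene-1-carbaldehyde F1. This is cycloisomerized in KH2PO4/K2HPO4-buffered MeCN (with catalytic CuI if needed) and comes back to the route at 17.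

Step 10 (double reduction). The first hydride may add 1,2 at C8 instead of at C1, a minor tautomer may be reduced at C6, or the free 7-OH may direct hydride to give the trans-diol or the C8a epimer. The fallback sets out from 17 and changes the order of events. The tertiary alcohol is acetylated first (Ac2O, DMAP, pyridine, rt) to (7R)-5-chloro-3-[(1E,3E,5R)-3,5-dimethylhepta-1,3-dien-1-yl]-7-methyl-6,8-dioxo-7,8-dihydro-6H-isochromen-7-yl acetate F2. NaBH4 in MeOH at −40 °C then reduces C1 and C8, now strictly anti to the non-chelating acetoxy group, to (7R,8R,8aR)-5-chloro-3-[(1E,3E,5R)-3,5-dimethylhepta-1,3-dien-1-yl]-8-hydroxy-7-methyl-6-oxo-1,7,8,8a-tetrahydro-6H-isochromen-7-yl acetate F3. Its cis 8-alkoxide takes over the acetyl group by 1,2-acyl shift (completed with catalytic K2CO3 in MeOH), so the fallback comes back to the route at 20 and step 11 falls away.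

Step 8 (Sonogashira on a bromide flanked by CHO and Cl, with free phenols). Oxidative addition may be too slow. The fallback sets out from 12 and 9. The less hindered bromide 12 is coupled first under the same palladium/copper conditions to give 6-[(3E,5E,7R)-5,7-dimethylnona-3,5-dien-1-yn-1-yl]-2,4-dihydroxy-3-methylbenzaldehyde F4. The one free ring position, activated by both phenols, is then chlorinated with NCS in MeCN at 0 °C, and the fallback comes back to the route at 14.

**Further compounds**
F1 | step 9 | (3R)-5-chloro-6-[(3E,5E,7R)-5,7-dimethylnona-3,5-dien-1-yn-1-yl]-2,3-dihydroxy-3-methyl-4-oxocyclohexa-1,5-diene-1-carbaldehyde | CC[C@@H](C)/C=C(C)/C=C/C#CC1=C(Cl)C(=O)[C@](C)(O)C(O)=C1C=O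
F2 | step 10 | (7R)-5-chloro-3-[(1E,3E,5R)-3,5-dimethylhepta-1,3-dien-1-yl]-7-methyl-6,8-dioxo-7,8-dihydro-6H-isochromen-7-yl acetate | CC[C@@H](C)/C=C(C)/C=C/C1=CC2=C(Cl)C(=O)[C@](C)(OC(C)=O)C(=O)C2=CO1
F3 | step 10 | (7R,8R,8aR)-5-chloro-3-[(1E,3E,5R)-3,5-dimethylhepta-1,3-dien-1-yl]-8-hydroxy-7-methyl-6-oxo-1,7,8,8a-tetrahydro-6H-isochromen-7-yl acetate | CC[C@@H](C)/C=C(C)/C=C/C1=CC2=C(Cl)C(=O)[C@](C)(OC(C)=O)[C@H](O)[C@H]2CO1
F4 | step 8 | 6-[(3E,5E,7R)-5,7-dimethylnona-3,5-dien-1-yn-1-yl]-2,4-dihydroxy-3-methylbenzaldehyde | CC[C@@H](C)/C=C(C)/C=C/C#Cc1cc(O)c(C)c(O)c1C=O
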